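(The data are simulated with made-up constants.)

What single product stands in each flask after 4.0 h, when the coupling partner goes from 1.00 equiv to 4.00 equiv? I start from what has been run.

| flask | substrate | coupling partner | capture agent | remark | time |
|---|---|---|---|---|---|
| eta | 11 mM | 1 equiv | 2.2 mM | run made earlier |  |
| delta | 22 mM | 1 equiv | 3.3 mM | run made earlier |  |
| amber | 11 mM | 1.00 equiv | 3.30 mM |  | 4.0 h |
| blue | 11 mM | 2.00 equiv | 3.30 mM |  | 4.0 h |
| violet | 11 mM | 4.00 equiv | 3.30 mM |  | 4.0 h |

- eta (time / min: single product / %, double product / %): 4.00: 16.2, 0.9; 6.00: 21.4, 3.6; 8.00: 26.3, 5.3; 15.0: 33.9, 9.1; 20.0: 34.7, 11.8; 30.0: 36.0, 17.8; 50.0: 34.3, 23.3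
- delta (time / min: single product / %, double product / %): 2.50: 20.8, 2.2; 8.00: 32.8, 10.0; 15.0: 35.8, 17.7; 20.0: 37.1, 21.4; 30.0: 35.6, 23.8; 40.0: 34.7, 26.8; 50.0: 32.1, 27.4

(each reading ± 0.5 percentage points)

- final single product, as a percentage of the substrate charged, for each flask in turn (amber, blue, violet)

I build the flask one process at a time, beginning with the first coupling alone. Substrate and partner start equal in the eta run, so the second-order rate integrates in closed form, with a the fraction of substrate left:

1/a − 1 = t/τ

I call τ the coupling time: the time scale of one coupling when the partner stands at 11 mM. The first eta reading has 17.1% of the substrate coupled, which gives τ = 0.323 h. With this step alone, amber would reach 92.5% single product.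

Next I add the second coupling. The eta peak reads 36.0%, close to the 36.8% that equal rate constants give (a selectivity factor near one), so I take them equal:

[single product]/[substrate charged] = −a ln a

At the peak of this reckoned curve, single plus 2 × double has spent 89.6% of an equivalent. So I expect amber's partner, the limiting reagent, to last just past that peak.

Last come the slower losses. Delta's single product falls from 37.1% to 32.1% late in the run, so for amber I commit to no more than that last reading.

With excess partner the second coupling is pseudo-first-order:

half-life of single product = τ ln(2) / equivalents

With blue's partner as charged this is 0.112 h, far shorter than 4.0 h. Blue's partner thins as it is used, so I expect a low single-digit to modest yield there, and violet's single product should be close to zero.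

The forecast gives 32%, 15% and 11%. Its amber value follows the tail of delta; its values for blue and violet rest on a cap on the capture agent, inferred from the remark that “delta stalls at about 6 turnovers per agent”. My coupling time carries no such cap, so I part from it on blue and violet.

The flasks give 19.3%, 2.90% and <0.001%.

    substrate + coupling partner → single product (k = 0.0863 M⁻¹ s⁻¹)
    coupling partner + single product → double product (k = 0.0696 M⁻¹ s⁻¹)
    2 coupling partner → self-condensation product (k = 0.00118 M⁻¹ s⁻¹)
    single product + capture agent → trapped intermediate (k = 0.0487 M⁻¹ s⁻¹)

In blue, the half-life of single product by the second coupling alone, with the partner as charged, is 0.13 h, far shorter than the 4.0 h of the run. Double product there stands at 77.5% and single product at 2.90% at the end. With violet's partner as charged, my coupling time puts 71.5 half-lives into the same 4.0 h, and violet's single product stands at 0.0115% at 2.00 h and <0.001% at 4.00 h.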